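A closed, stirred flask holds substrate, partner and a precatalyst that releases the working catalyst slowly, and the blue, red and violet runs share one charge and differ in time.

| setting | blue | red | violet |
|---|---|---|---|
| substrate | 1.0 M | 1.0 M | 1.0 M |
| partner | 1.30 equiv | 1.30 equiv | 1.30 equiv |
| precatalyst | 2.3 mol% | 2.3 mol% | 2.3 mol% |
| time | 48 h | 120 h | 288 h |

    partner + free catalyst → catalyst intermediate A (k1 = 5.29 × 10⁻⁴ L mol⁻¹ s⁻¹)
    substrate + catalyst intermediate A → catalyst intermediate B (k2 = 5.85 × 10⁻⁴ L mol⁻¹ s⁻¹)
    catalyst intermediate B ⇌ catalyst intermediate C (K3 = 44.1, k3 = 5.96 × 10⁻⁴ s⁻¹)
    catalyst intermediate C ⇌ free catalyst + product (K4 = 71.4 M, k4 = 0.0176 s⁻¹)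
    precatalyst → free catalyst (k5 = 2.01 × 10⁻⁶ s⁻¹)

* which of these there is most of at the end, counted by the substrate in it, blue (catalyst intermediate C / product / substrate / catalyst intermediate B)
* which of these there is most of at the end, counted by the substrate in it, red (catalyst intermediate C / product / substrate / catalyst intermediate B)
* which of these there is most of at the end, counted by the substrate in it, violet (catalyst intermediate C / product / substrate / catalyst intermediate B)
* amount of the one of these that there is most of at the end, in percent of the substrate charged, blue
* amount of the one of these that there is most of at the end, in percent of the substrate charged, red
* amount of the one of these that there is most of at the end, in percent of the substrate charged, violet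

Two of us disputed blue, and we began from the same reckoning. With substrate the limiting reagent and partner at 1.30 equiv, I turn each constant into a time at the charged amounts. A catalyst waits 24.2 min for partner and 28.5 min for substrate, spends 28.0 min in the change from catalyst intermediate B to catalyst intermediate C, and 0.947 min in giving up product. These times add, since one catalyst takes the steps in turn, and I neglect the back steps. One turn therefore costs 81.6 min at the start.

The waits lengthen as substrate and partner are used. Summing them up to a conversion of 0.5 gives 49.5 min. This is the midpoint bill: the catalyst time, meaning the fraction of the charge present as catalyst multiplied by the time it works, that product needs to draw level with substrate.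

My colleague held the loading view, in which the whole 2.3 mol% works from the first minute. Blue then collects 66.2 min, which is more than the bill, so product leads in blue.

I held the release view. Because the precatalyst half-life of 96 h is longer than blue's 48 h, blue collects 10.3 min, less than the bill. Even at the starting pace that is 12.6% conversion, so substrate leads in blue. Red collects 54.9 min, narrowly over the bill, and violet 230 min, well over it, so I expected product to lead in both.

The loading view keeps the long run. The mean released share is 15.6% over blue, but over 2880 h it reaches 95.2%.

The forecast, on my side, gave substrate at 87.9% for blue, product at 53.9% for red and product at 99.5% for violet, opening from “The precatalyst activates slowly”.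

The flasks gave substrate at 87.9% in blue, product at 53.7% in red and product at 99.5% in violet. At 48.0 h, blue still held 70.7% of its catalyst as precatalyst. Red's narrow margin over the bill shows in its substrate, 46.0%, not far behind its product. The flask like red but with 1.4 mol% of precatalyst collects 33.4 min, under the 49.5 min bill. At its end that flask still held 64% of the charged substrate, unbound, against product at 35.8%.

All constants come from no measurement; the result is computed.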